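**Retrosynthetic overview**
- The target comes from the silyl ether of its 3-ketone: the C3 carbinol is set last by chelation-controlled reduction, and the lactone carbonyl comes from oxidation of a 12,16-ether (a 3-methyleneoxepane).
- The 14-membered carbocycle is closed at C3–C4 by a light-driven, samarium-catalysed pinacol coupling of an aldehyde with a methyl ketone.
- The oxepane comes from a Baeyer–Villiger lactone: tert-butoxide opens it and the freed C12 alkoxide displaces an allylic chloride.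
- The C11–C12 bond and the quaternary C12 come from a Mukaiyama aldol between the silyl enol ether of (S)-10-chlorocarvone and a C4–C11 keto-aldehyde cut from nerylacetone.
- Ring order: carvone six-membered ring (bought, ring-expanded by Baeyer–Villiger, then opened) → oxepane → 14-membered carbocycle → ε-lactone by oxidation of the oxepane.

Assumption: locants C1–C20 follow cembrane numbering of the target (C1 carries the acrylate unit, C16 is the lactone carbonyl, C17 the exocyclic methylene, C18/C19/C20 the methyls on C4/C8/C12); nerylacetone is bought as the pure 5Z isomer. TBS = tert-butyldimethylsilyl.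

**Route**

Step 1
Reactants: 1 nerylacetone, (5Z)-6,10-dimethylundeca-5,9-dien-2-one
Product: 3 (5Z)-8-(3,3-dimethyloxiran-2-yl)-6-methyloct-5-en-2-one (racemic), via bromohydrin 2 (not isolated)
Conditions: NBS, THF/H2O, 0 °C; then K2CO3, MeOH, rt
Reagents that add atoms: water, O
Why: Terminal-selective bromohydrin formation in aqueous THF (van Tamelen conditions) followed by intramolecular Williamson closure gives the terminal epoxide; its stereocentre is racemic and is destroyed in step 2.

Step 2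
Reactants: 3 (5Z)-8-(3,3-dimethyloxiran-2-yl)-6-methyloct-5-en-2-one
Product: 4 (4Z)-4-methyl-8-oxonon-4-enal
Conditions: H5IO6, THF/H2O, 0 °C → rt
Reagents that add atoms: none
Why: Periodic acid hydrolyses the epoxide and cleaves the glycol (Malaprade-type cleavage), releasing acetone and leaving the Z-alkene and the methyl ketone untouched; no stereocentre remains.

Step 3
Reactants: 5 (S)-(+)-carvone
Product: 6 (5S)-5-(3-chloroprop-1-en-2-yl)-2-methylcyclohex-2-en-1-one
Conditions: Ca(OCl)2, CO2 (dry ice), CH2Cl2/H2O, 0 °C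
Reagents that add atoms: calcium hypochlorite, [Ca+2].[O-]Cl.[O-]Cl
Why: Ene-type allylic chlorination by hypochlorous acid made in situ attacks only the electron-rich 1,1-disubstituted alkene (the enone alkene is deactivated) with transposition of the double bond, and the bought C1 stereocentre is not touched.

Step 4
Reactants: 6 (5S)-5-(3-chloroprop-1-en-2-yl)-2-methylcyclohex-2-en-1-one
Product: 8 tert-butyl{[(5S)-5-(3-chloroprop-1-en-2-yl)-2-methylcyclohex-1-en-1-yl]oxy}dimethylsilane, via lithium enolate 7 (not isolated)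
Conditions: LiBH(s-Bu)3, THF, −78 °C; then TBSOTf, −78 → 0 °C
Reagents that add atoms: tert-butyldimethylsilyl triflate, CC(C)(C)[Si](C)(C)OS(=O)(=O)C(F)(F)F
Why: Conjugate (1,4) hydride reduction gives the regiodefined tetrasubstituted lithium enolate, which is O-silylated at once (silyl enol ether formation) so it cannot alkylate the allylic chloride; no stereocentre is formed.

Step 5
Reactants: 8 tert-butyl{[(5S)-5-(3-chloroprop-1-en-2-yl)-2-methylcyclohex-1-en-1-yl]oxy}dimethylsilane; 4 (4Z)-4-methyl-8-oxonon-4-enal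
Product: 9 (2S,5S)-2-[(1R,4Z)-1-(TBS-oxy)-4-methyl-8-oxonon-4-en-1-yl]-5-(3-chloroprop-1-en-2-yl)-2-methylcyclohexan-1-one
Conditions: Tf2NH (2 mol %), CH2Cl2, −78 °C
Reagents that add atoms: none
Why: Mukaiyama aldol addition with silyl transfer, selective for the aldehyde over the methyl ketone; axial attack on the half-chair enol ether with the C1 side chain equatorial puts the new bond at C12 cis to that side chain (the sense known for dihydrocarvone enolates), and the open antiperiplanar transition state places the aldehyde chain next to the small C12 methyl instead of the ring methylene, giving (11R).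

Step 6
Reactants: 9 (2S,5S)-2-[(1R,4Z)-1-(TBS-oxy)-4-methyl-8-oxonon-4-en-1-yl]-5-(3-chloroprop-1-en-2-yl)-2-methylcyclohexan-1-one
Product: 10 (4S,7S)-7-[(1R,4Z)-1-(TBS-oxy)-4-methyl-8-oxonon-4-en-1-yl]-4-(3-chloroprop-1-en-2-yl)-7-methyloxepan-2-one
Conditions: (TMSO)2, TMSOTf (10 mol %), CH2Cl2, −40 °C
Reagents that add atoms: bis(trimethylsilyl) peroxide, C[Si](C)(C)OO[Si](C)(C)C
Why: Baeyer–Villiger oxidation in which the quaternary C12 migrates in preference to the C2 methylene and with retention, the acyclic methyl ketone reacts far more slowly, and the silyl peroxide system does not epoxidise the alkenes.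

Step 7
Reactants: 10 (4S,7S)-7-[(1R,4Z)-1-(TBS-oxy)-4-methyl-8-oxonon-4-en-1-yl]-4-(3-chloroprop-1-en-2-yl)-7-methyloxepan-2-one
Product: 12 tert-butyl 2-[(2S,5S)-2-[(1R,4Z)-1-(TBS-oxy)-4-methyl-8-oxonon-4-en-1-yl]-2-methyl-6-methylideneoxepan-5-yl]acetate, via potassium alkoxide 11 (not isolated)
Conditions: KOt-Bu, THF, −20 °C → rt
Reagents that add atoms: potassium tert-butoxide, CC(C)(C)[O-].[K+]
Why: Transesterification of the strained lactone by tert-butoxide frees the tertiary C12 alkoxide, which closes the oxepane by intramolecular Williamson etherification on the symmetric 2-substituted allyl chloride, while tert-butoxide is too hindered to displace the chloride itself; no stereocentre is touched and the C12–O–C16 link of the later lactone is fixed.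

Step 8
Reactants: 12 tert-butyl 2-[(2S,5S)-2-[(1R,4Z)-1-(TBS-oxy)-4-methyl-8-oxonon-4-en-1-yl]-2-methyl-6-methylideneoxepan-5-yl]acetate
Product: 13 2-[(2S,5S)-2-[(1R,4Z)-1-(TBS-oxy)-8-hydroxy-4-methylnon-4-en-1-yl]-2-methyl-6-methylideneoxepan-5-yl]ethan-1-ol (both C4 carbinol epimers)
Conditions: LiAlH4, THF, 0 °C
Reagents that add atoms: none
Why: Hydride reduction of the ester to the primary alcohol also reduces the methyl ketone, giving a C4 carbinol mixture that is erased in step 9.

Step 9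
Reactants: 13 2-[(2S,5S)-2-[(1R,4Z)-1-(TBS-oxy)-8-hydroxy-4-methylnon-4-en-1-yl]-2-methyl-6-methylideneoxepan-5-yl]ethan-1-ol
Product: 14 2-[(2S,5S)-2-[(1R,4Z)-1-(TBS-oxy)-4-methyl-8-oxonon-4-en-1-yl]-2-methyl-6-methylideneoxepan-5-yl]acetaldehyde
Conditions: Dess–Martin periodinane, CH2Cl2, rt
Reagents that add atoms: none
Why: Dess–Martin oxidation turns the primary and secondary alcohols into the aldehyde and methyl ketone under neutral conditions that spare the silyl ether, the allylic ether and both alkenes.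

Step 10
Reactants: 14 2-[(2S,5S)-2-[(1R,4Z)-1-(TBS-oxy)-4-methyl-8-oxonon-4-en-1-yl]-2-methyl-6-methylideneoxepan-5-yl]acetaldehyde
Product: 15 (1S,3S,4R,7Z,11R,12S)-11-(TBS-oxy)-12,16-epoxycembra-7,15(17)-diene-3,4-diol
Conditions: SmI2 (10 mol %), Hantzsch ester (1.5 equiv), THF (2 mM), 405 nm LEDs, rt
Reagents that add atoms: none
Why: Proposed new method: a light-driven, samarium-catalysed intramolecular aldehyde–ketone pinacol coupling used as a macrocyclisation, in which photoexcited Hantzsch ester reduces trivalent to divalent samarium, the samarium-bound aldehyde ketyl adds to the ketone held on the same metal, and the trivalent samarium diolate is protonated by the oxidised Hantzsch ester so the metal turns over; both oxygens are bridged during C3–C4 bond formation (ring-cis diol) and the C4 methyl is expected on the outer face of the forming ring away from the oxepane (substrate control by C1, C11, C12) to give (4R), while C3 is re-set in step 12 so its 3-epimer also serves; closest known reaction types are stoichiometric SmI2 or low-valent titanium pinacol macrocyclisations of keto-aldehydes and photodriven samarium-catalysed intermolecular pinacol couplings.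

Step 11
Reactants: 15 (1S,3S,4R,7Z,11R,12S)-11-(TBS-oxy)-12,16-epoxycembra-7,15(17)-diene-3,4-diol
Product: 16 (1S,4R,7Z,11R,12S)-11-(TBS-oxy)-4-hydroxy-3-oxocembra-7,15(17)-dien-16,12-olide
Conditions: pyridinium chlorochromate (pyH)[CrO3Cl] (6 equiv), 4 Å MS, CH2Cl2, rt → 40 °C
Reagents that add atoms: pyridinium chlorochromate, [O-][Cr](=O)(=O)Cl.c1cc[nH+]cc1
Why: Chromate oxidation converts the secondary C3 carbinol to the α-ketol and the doubly activated O–CH2–C(=CH2) methylene of the cyclic allylic ether to the lactone carbonyl (allylic ether to unsaturated lactone oxidation by hexavalent chromium), while the tertiary C4 hydroxyl and the silyl ether cannot react; the C3 centre is deliberately erased.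

Step 12
Reactants: 16 (1S,4R,7Z,11R,12S)-11-(TBS-oxy)-4-hydroxy-3-oxocembra-7,15(17)-dien-16,12-olide
Product: 18 (1S,3S,4R,7Z,11R,12S)-3,4,11-trihydroxycembra-7,15(17)-dien-16,12-olide (target), via silyl ether 17 (not isolated)
Conditions: Zn(BH4)2, Et2O, −30 °C; then HF·pyridine, THF, 0 °C → rt
Reagents that add atoms: none
Why: Chelation-controlled (Cram chelate) reduction in which zinc bridges the C3 carbonyl and the C4 hydroxyl and hydride enters from the face of the small exocyclic C4 methyl, setting (3S) next to (4R) without touching the α-methylene lactone; fluoride then removes the silyl group under non-equilibrating conditions.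

**Compound list**

1 | nerylacetone, (5Z)-6,10-dimethylundeca-5,9-dien-2-one | CC(=O)CC/C=C(/C)CCC=C(C)C | starting material
2 | (5Z)-9-bromo-10-hydroxy-6,10-dimethylundec-5-en-2-one (racemic) | CC(=O)CC/C=C(/C)CCC(Br)C(C)(C)O | intermediate
3 | (5Z)-8-(3,3-dimethyloxiran-2-yl)-6-methyloct-5-en-2-one (racemic) | CC(=O)CC/C=C(/C)CCC1OC1(C)C | intermediate
4 | (4Z)-4-methyl-8-oxonon-4-enal | CC(=O)CC/C=C(/C)CCC=O | intermediate
5 | (S)-(+)-carvone | CC1=CC[C@@H](CC1=O)C(C)=C | starting material
6 | (5S)-5-(3-chloroprop-1-en-2-yl)-2-methylcyclohex-2-en-1-one | CC1=CC[C@@H](CC1=O)C(=C)CCl | intermediate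
7 | lithium (5S)-5-(3-chloroprop-1-en-2-yl)-2-methylcyclohex-1-en-1-olate | [Li+].CC1=C([O-])C[C@@H](C(=C)CCl)CC1 | intermediate
8 | tert-butyl{[(5S)-5-(3-chloroprop-1-en-2-yl)-2-methylcyclohex-1-en-1-yl]oxy}dimethylsilane | CC1=C(O[Si](C)(C)C(C)(C)C)C[C@@H](C(=C)CCl)CC1 | intermediate
9 | (2S,5S)-2-[(1R,4Z)-1-(TBS-oxy)-4-methyl-8-oxonon-4-en-1-yl]-5-(3-chloroprop-1-en-2-yl)-2-methylcyclohexan-1-one | CC(=O)CC/C=C(/C)CC[C@@H](O[Si](C)(C)C(C)(C)C)[C@]1(C)CC[C@H](C(=C)CCl)CC1=O | intermediate
10 | (4S,7S)-7-[(1R,4Z)-1-(TBS-oxy)-4-methyl-8-oxonon-4-en-1-yl]-4-(3-chloroprop-1-en-2-yl)-7-methyloxepan-2-one | CC(=O)CC/C=C(/C)CC[C@@H](O[Si](C)(C)C(C)(C)C)[C@]1(C)CC[C@H](C(=C)CCl)CC(=O)O1 | intermediate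
11 | potassium alkoxide of tert-butyl (3S,6S,7R,10Z)-7-(TBS-oxy)-3-(3-chloroprop-1-en-2-yl)-6-hydroxy-6,10-dimethyl-14-oxopentadec-10-enoate | [K+].CC(C)(C)OC(=O)C[C@@H](C(=C)CCl)CC[C@](C)([O-])[C@H](O[Si](C)(C)C(C)(C)C)CC/C(C)=C\CCC(C)=O | intermediate
12 | tert-butyl 2-[(2S,5S)-2-[(1R,4Z)-1-(TBS-oxy)-4-methyl-8-oxonon-4-en-1-yl]-2-methyl-6-methylideneoxepan-5-yl]acetate | CC(C)(C)OC(=O)C[C@@H]1CC[C@](C)(OCC1=C)[C@H](O[Si](C)(C)C(C)(C)C)CC/C(C)=C\CCC(C)=O | intermediate
13 | 2-[(2S,5S)-2-[(1R,4Z)-1-(TBS-oxy)-8-hydroxy-4-methylnon-4-en-1-yl]-2-methyl-6-methylideneoxepan-5-yl]ethan-1-ol (C4 carbinol epimers) | OCC[C@@H]1CC[C@](C)(OCC1=C)[C@H](O[Si](C)(C)C(C)(C)C)CC/C(C)=C\CCC(C)O | intermediate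
14 | 2-[(2S,5S)-2-[(1R,4Z)-1-(TBS-oxy)-4-methyl-8-oxonon-4-en-1-yl]-2-methyl-6-methylideneoxepan-5-yl]acetaldehyde | O=CC[C@@H]1CC[C@](C)(OCC1=C)[C@H](O[Si](C)(C)C(C)(C)C)CC/C(C)=C\CCC(C)=O | intermediate
15 | (1S,3S,4R,7Z,11R,12S)-11-(TBS-oxy)-12,16-epoxycembra-7,15(17)-diene-3,4-diol | C=C1CO[C@@]2(C)CC[C@H]1C[C@H](O)[C@](C)(O)CC/C=C(/C)CC[C@H]2O[Si](C)(C)C(C)(C)C | intermediate
16 | (1S,4R,7Z,11R,12S)-11-(TBS-oxy)-4-hydroxy-3-oxocembra-7,15(17)-dien-16,12-olide | C=C1C(=O)O[C@@]2(C)CC[C@H]1CC(=O)[C@](C)(O)CC/C=C(/C)CC[C@H]2O[Si](C)(C)C(C)(C)C | intermediate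
17 | (1S,3S,4R,7Z,11R,12S)-11-(TBS-oxy)-3,4-dihydroxycembra-7,15(17)-dien-16,12-olide | C=C1C(=O)O[C@@]2(C)CC[C@H]1C[C@H](O)[C@](C)(O)CC/C=C(/C)CC[C@H]2O[Si](C)(C)C(C)(C)C | intermediate
18 | (1S,3S,4R,7Z,11R,12S)-3,4,11-trihydroxycembra-7,15(17)-dien-16,12-olide, CNP0263298.4 | C=C1C(=O)O[C@@]2(C)CC[C@H]1C[C@H](O)[C@](C)(O)CC/C=C(/C)CC[C@H]2O | target

**Step count and risks**

Total step count: 12. Longest linear sequence: 10 steps (5 → 18, steps 3–12); steps 1–2 form the side branch.

The three steps most likely to fail: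

Step 10 (the new step). The ring closure competes with simple reduction and dimerisation, and the C4 configuration rests on macrocyclic substrate control alone. The fallback uses known chemistry, sets out from 12 and comes back at 16. KN(SiMe3)2 and PhNTf2 convert the methyl ketone of 12 into the enol triflate F4. i-Bu2AlH at −78 °C reduces the tert-butyl ester to the aldehyde F5. A Nozaki–Hiyama–Kishi macrocyclisation (CrCl2, catalytic NiCl2, DMF/THF, high dilution) closes the C3–C4 bond to the allylic alcohol F6 (C3 epimers). Dess–Martin periodinane gives the α-methylene ketone F7. Mukaiyama-type α-hydroxylation of the enone (Mn(dpm)3, PhSiH3, O2, then P(OEt)3) gives the α-ketol F8, whose C4 centre again rests on substrate control. The chromate oxidation of step 11 then converts the oxepane of F8 into the lactone 16.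

Step 5. The hindered tetrasubstituted enol ether may react slowly, and the C11 selectivity rests on a small methyl-versus-methylene difference in an open transition state. The fallback sets out from 12 (carried through steps 6 and 7 as a C11 epimer mixture) and comes back at 12. HF·pyridine removes the silyl group to give the carbinol F1. Dess–Martin periodinane gives the C11 ketone F2. Zn(BH4)2 in Et2O at −78 °C reduces F2 under chelation between the ketone and the oxepane oxygen, hydride entering from the C12 methyl face, to give the single (11R)-carbinol F3; the chelated ketone should react faster than the remote methyl ketone. TBSOTf with 2,6-lutidine returns 12.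

Step 11. The chromate may attack the allylic methylenes at C6 and C9 or cleave the 3,4-glycol. The fallback sets out from 15 and comes back at 18, and needs the (3S,4R)-diol from step 10. 2,2-Dimethoxypropane with pyridinium tosylate protects the diol as the acetonide F9. The same chromate oxidation, now without any free carbinol, gives the lactone acetonide F10. Aqueous HF in MeCN removes the acetal and the silyl group to give 18, so the C3 oxidation–reduction detour is avoided.

**Further compounds**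

F1 | step 5 | tert-butyl 2-[(2S,5S)-2-[(4Z)-1-hydroxy-4-methyl-8-oxonon-4-en-1-yl]-2-methyl-6-methylideneoxepan-5-yl]acetate (C11 epimers) | CC(C)(C)OC(=O)C[C@@H]1CC[C@](C)(OCC1=C)C(O)CC/C(C)=C\CCC(C)=O
F2 | step 5 | tert-butyl 2-[(2S,5S)-2-methyl-6-methylidene-2-[(4Z)-4-methyl-1,8-dioxonon-4-en-1-yl]oxepan-5-yl]acetate | CC(C)(C)OC(=O)C[C@@H]1CC[C@](C)(OCC1=C)C(=O)CC/C(C)=C\CCC(C)=O
F3 | step 5 | tert-butyl 2-[(2S,5S)-2-[(1R,4Z)-1-hydroxy-4-methyl-8-oxonon-4-en-1-yl]-2-methyl-6-methylideneoxepan-5-yl]acetate | CC(C)(C)OC(=O)C[C@@H]1CC[C@](C)(OCC1=C)[C@H](O)CC/C(C)=C\CCC(C)=O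
F4 | step 10 | tert-butyl 2-[(2S,5S)-2-[(1R,4Z)-1-(TBS-oxy)-4-methyl-8-(trifluoromethylsulfonyloxy)nona-4,8-dien-1-yl]-2-methyl-6-methylideneoxepan-5-yl]acetate | CC(C)(C)OC(=O)C[C@@H]1CC[C@](C)(OCC1=C)[C@H](O[Si](C)(C)C(C)(C)C)CC/C(C)=C\CCC(=C)OS(=O)(=O)C(F)(F)F
F5 | step 10 | 2-[(2S,5S)-2-[(1R,4Z)-1-(TBS-oxy)-4-methyl-8-(trifluoromethylsulfonyloxy)nona-4,8-dien-1-yl]-2-methyl-6-methylideneoxepan-5-yl]acetaldehyde | O=CC[C@@H]1CC[C@](C)(OCC1=C)[C@H](O[Si](C)(C)C(C)(C)C)CC/C(C)=C\CCC(=C)OS(=O)(=O)C(F)(F)F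
F6 | step 10 | (1S,7Z,11R,12S)-11-(TBS-oxy)-12,16-epoxycembra-4(18),7,15(17)-trien-3-ol (C3 epimers) | C=C1CO[C@@]2(C)CC[C@H]1CC(O)C(=C)CC/C=C(/C)CC[C@H]2O[Si](C)(C)C(C)(C)C
F7 | step 10 | (1S,7Z,11R,12S)-11-(TBS-oxy)-12,16-epoxycembra-4(18),7,15(17)-trien-3-one | C=C1CO[C@@]2(C)CC[C@H]1CC(=O)C(=C)CC/C=C(/C)CC[C@H]2O[Si](C)(C)C(C)(C)C
F8 | step 10 | (1S,4R,7Z,11R,12S)-11-(TBS-oxy)-12,16-epoxy-4-hydroxycembra-7,15(17)-dien-3-one | C=C1CO[C@@]2(C)CC[C@H]1CC(=O)[C@](C)(O)CC/C=C(/C)CC[C@H]2O[Si](C)(C)C(C)(C)C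
F9 | step 11 | 3,4-O-isopropylidene acetal of (1S,3S,4R,7Z,11R,12S)-11-(TBS-oxy)-12,16-epoxycembra-7,15(17)-diene-3,4-diol | C=C1CO[C@@]2(C)CC[C@H]1C[C@@H]3OC(C)(C)O[C@]3(C)CC/C=C(/C)CC[C@H]2O[Si](C)(C)C(C)(C)C
F10 | step 11 | 3,4-O-isopropylidene acetal of (1S,3S,4R,7Z,11R,12S)-11-(TBS-oxy)-3,4-dihydroxycembra-7,15(17)-dien-16,12-olide | C=C1C(=O)O[C@@]2(C)CC[C@H]1C[C@@H]3OC(C)(C)O[C@]3(C)CC/C=C(/C)CC[C@H]2O[Si](C)(C)C(C)(C)C
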